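## Structural features

The target is a flavone: benzo ring A is fused to the γ-pyrone ring C (O1, C2=C3, C4=O), and aryl ring B is bonded through C1' to C2. There is no stereocentre, so nothing has to be relayed between neighbouring centres, and every problem is one of constitution. Six oxygen substituents must be sorted into three methyl ethers (C6, C7, C2') and three free phenols (C5, C3', C5'). Ring A is the easy half, because its 5-OH is hydrogen-bonded to the C4 carbonyl and can be freed selectively from a 5,6,7-trimethoxy precursor. The real difficulty is ring B, a 1,2,4-trioxygenated benzene whose only methyl ether (C2') lies between the inter-ring bond and a free hydroxyl (C3'); this pattern cannot be reached by selective methylation or demethylation of a simple arene. Sensitive sites are the electron-rich ring B (oxidation, nitrosation, halogenation), C8–H of ring A (electrophiles) and C2 of the pyrone, which strong nucleophiles attack with ring opening. The key step uses the fact that C2'(OMe)–C3'(O)–C4'H–C5'(O) is the carbon and oxygen pattern of a 4-methoxyacetoacetate, while C1' and C6' can be carried on C2 of ring C as a nitroalkene, so ring B can be built from a trioxygenated diene and a two-carbon alkyne equivalent.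

## Logic of the disconnections

16 is cut at C1'–C2' and C5'–C6', which removes ring B as a whole and leads to 9 and 12. This is the cut that delivers the three ring B oxygens already differentiated, with methyl on the C2' oxygen only. The gain is that a hexa-oxygenated flavone becomes a bicyclic chromone plus a four-carbon chain, and all ring A chemistry is finished before ring B exists. The forward step must join the methoxy-bearing terminus of 12 to the carbon of 9 attached to C2, must expel the nitro group and not the C2' methoxy group, and must keep the acidic 5-OH of 9 away from the proton-sensitive 12. For that reason the 5-OH is silylated in the flask (13), and adduct 14 is hydrolysed to 15 before any base is added.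

12 is traced through 11 to 10 by removing the O–Si bonds at C1 and C3. 10 already holds the four carbons and three oxygens in the right places with the methyl group on the right oxygen, and it is commercial. The forward steps demand γ-deprotonation, silylation on oxygen and not on carbon, and strict exclusion of moisture.

9 is cut at the side-chain C=C bond (the future C1'–C6') to 7 and 8. This is the standard condensative cut of a nitroalkene and costs one commercial one-carbon unit. The condensation must give the E alkene and must not damage ring C, which calls for an acidic medium.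

7 is derived from 5 by cutting the O–CH3 bond at C5 and the two C–O bonds of the acetal. The C5 ether differs from those at C6 and C7 only through its peri relation to C4=O, and this distinction is used while no other chelating or electron-rich ring is present; the aldehyde stays masked until then. The gain is a fully methylated, robust chromone. The Lewis acid must stop after the peri ether.

5 is cut at C2–C3 and O1–C2 of ring C to 2 and 3. This brings the C2 substituent in at the aldehyde oxidation level, so no methyl group has to be oxidised later with a toxic selenium reagent. Ring C disappears, leaving an acetophenone and a two-carbon ester. The forward step must acylate a hindered ketone enolate next to a phenoxide; ring closure can use only the single phenol, so no isomeric chromone can form.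

2 is cut at the C4a–C4 aryl–acyl bond to 1 and a two-carbon acyl donor. The symmetry of 1 makes the two free ring positions identical, so only one ketone can form, and 1 already carries all ring A oxygens. The acylation must occur on carbon ortho to the hydroxyl without cleaving a methyl ether.

## Other disconnections considered

Alternative 1: The cut is through C3–C4 and O1–C2, with an isoxazole standing in for the C2–C3–C4 diketone. In the forward step hydroximoyl chloride A1 would be dehydrochlorinated with Et3N to nitrile oxide A2, which should add to the terminal alkyne A3 to give the 3,5-diarylisoxazole A4.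
- In its favour: nitrile oxide additions to terminal alkynes are regiochemically dependable, the two ortho substituents of A2 slow its dimerisation, and the union is fully convergent.
- Where it is better: the key bond formation is more predictable than the chosen cycloaddition, whose diene and acceptor pair is untested.
- Against it: A3 contains the whole ring B problem, which must be solved by a separate multistep arene synthesis with orthogonal protection, so the difficulty is moved and not removed.
- Against it: A4 still needs N–O cleavage, hydrolysis, closure of ring C, removal of three benzyl groups and cleavage of the C5 methyl ether. The last operation must tell the C5 ether from the C2' ether with ring B in place, which the chosen plan avoids.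
- Comparison: both plans are cycloadditions followed by unmasking. The alternative trades risk in one step for a clearly longer sequence.

Alternative 2: Ring C is cut at O1–C8a, C4a–C4 and O1–C2. CsF would release aryne A6 from silyl triflate A5. The carboxylate of propiolic acid A7 should add through oxygen to the aryne carbon remote from the flanking methoxy group, the aryl anion then attacks the acyl carbon, and the ortho-hydroxyaryl ynone closes by 6-endo attack to give flavone A8.
- In its favour: three bonds of ring C form in one flask.
- Where it is equal or better: the methoxy group next to the aryne directs the addition in the required sense, so regiocontrol is the equal of the nitro control in the chosen plan; in convergence it is the better.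
- Against it: A5 needs about three steps from compound 1, and A7 again presupposes the ring B pattern.
- Against it: closure in the 5-exo mode competes with the 6-endo mode.
- Against it: A8 ends with the hardest selectivity problem, C5 versus C2' ether cleavage alongside debenzylation.
- Comparison: the alternative is longer overall, and the chosen plan settles the ether selectivity before ring B exists.

Alternative 3: Ring B is cut at C1'–C2' and C3'–C4', to enone A9 and dimethyl methoxymalonate A10. With NaOMe the malonate anion should add to the enone carbon attached to C2, and the methyl ketone enolate then acylates on one ester (6-exo-trig Claisen closure) to give cyclohexane-1,3-dione A11.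
- In its favour: Michael–Claisen annulation is textbook chemistry with cheap reagents, A9 is one olefination from compound 7 of the chosen route, and the ring B oxygens again arrive differentiated.
- Where it is better: precedent for the ring-forming step is stronger than for the chosen cycloaddition.
- Against it: A11 is one decarboxylation and one dehydrogenation short of the arene, and the dehydrogenation must be done next to a free phenol and the electrophile-prone C8–H.
- Against it: methoxide may open ring C, and the quaternary C2' invites retro-Claisen cleavage.
- Comparison: in the chosen plan the nitro group carries the missing oxidation level and leaves as nitrous acid in the same flask, which saves two to three steps at the price of weaker precedent. This alternative is therefore kept as the fallback for the key step.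

Key step: step 7

Remark on the chemistry: the double-bond geometries written for 11 and 12 are those of the expected major isomers, and the stereocentres of 14 and 15 are left undefined (diastereomer mixtures); all of them disappear when ring B aromatises.

## Route

Step 1
Reactants: 1 3,4,5-trimethoxyphenol
Product: 2 1-(6-hydroxy-2,3,4-trimethoxyphenyl)ethan-1-one
Conditions: AcOH, BF3·OEt2, 90 °C; then H2O
Reagents that add atoms: acetic acid, CC(=O)O
Why: Friedel–Crafts C-acetylation of a very electron-rich phenol promoted by BF3 (the one-flask counterpart of O-acetylation and Fries rearrangement); the two free ring positions are equivalent by symmetry, each ortho to OH and para to a methoxy group, and the hydrogen-bonded ortho-hydroxy ketone is deactivated toward a second acylation.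

Step 2
Reactants: 2 1-(6-hydroxy-2,3,4-trimethoxyphenyl)ethan-1-one; 3 methyl 2,2-dimethoxyacetate
Product: 5 2-(dimethoxymethyl)-5,6,7-trimethoxy-4H-chromen-4-one, via diketone 4 (not isolated)
Conditions: NaH (4 equiv), THF, 0 °C → reflux; then HCl/MeOH, 60 °C
Reagents that add atoms: none
Why: Crossed Claisen condensation of the phenoxide–enolate dianion of 2 with an ester that does not readily self-condense gives 4, and acid then closes ring C by addition of the only phenol to the acetal-flanked carbonyl and loss of water; methanol as solvent keeps the future aldehyde as its dimethyl acetal.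

Step 3
Reactants: 5 2-(dimethoxymethyl)-5,6,7-trimethoxy-4H-chromen-4-one
Product: 7 5-hydroxy-6,7-dimethoxy-4-oxo-4H-chromene-2-carbaldehyde, via chloro ether boron chelate 6 (not isolated)
Conditions: BCl3 (3 equiv), CH2Cl2, −78 → 0 °C; then 2 M HCl, THF, 40 °C
Reagents that add atoms: water, O
Why: Chelation-directed Lewis acid ether cleavage: BCl3 bound to the C4 carbonyl cleaves only the peri C5 methyl ether (chloride attacks the methyl group) and leaves the C6 and C7 ethers at or below 0 °C. The same reagent converts the dimethyl acetal into the α-chloro ether of 6, which warm aqueous acid hydrolyses to the aldehyde together with the boron–oxygen bonds.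

Step 4
Reactants: 7 5-hydroxy-6,7-dimethoxy-4-oxo-4H-chromene-2-carbaldehyde; 8 nitromethane
Product: 9 5-hydroxy-6,7-dimethoxy-2-[(E)-2-nitroethenyl]-4H-chromen-4-one
Conditions: NH4OAc (0.3 equiv), AcOH, 90 °C
Reagents that add atoms: none
Why: Henry (nitroaldol) condensation under ammonium acetate catalysis; the strongly electrophilic aldehyde adds the nitronate and the β-nitro alcohol dehydrates in hot acetic acid to the conjugated, thermodynamically preferred E alkene. The acidic medium spares the base-sensitive pyrone and the chelated 5-OH.

Step 5
Reactants: 10 methyl 4-methoxy-3-oxobutanoate (methyl 4-methoxyacetoacetate)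
Product: 11 methyl (2Z)-4-methoxy-3-[(trimethylsilyl)oxy]but-2-enoate
Conditions: Me3SiCl, Et3N, toluene, rt
Reagents that add atoms: chlorotrimethylsilane, C[Si](C)(C)Cl
Why: O-Silylation of the enol form of a β-keto ester with Me3SiCl and Et3N (silyl enol ether formation); the conjugated enol ether is the only product expected, and the ammonium salt is filtered off under exclusion of moisture.

Step 6
Reactants: 11 methyl (2Z)-4-methoxy-3-[(trimethylsilyl)oxy]but-2-enoate
Product: 12 (1Z,3Z)-1,4-dimethoxy-1,3-bis[(trimethylsilyl)oxy]buta-1,3-diene
Conditions: LiN(iPr)2, THF, −78 °C; then Me3SiCl, −78 → 0 °C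
Reagents that add atoms: chlorotrimethylsilane, C[Si](C)(C)Cl
Why: Kinetic γ-deprotonation of the vinylogous ester by LiN(iPr)2 gives the extended ester enolate, which Me3SiCl traps on oxygen as the ketene silyl acetal (the standard preparation of 1-alkoxy-1,3-bis(silyloxy)dienes); low temperature suppresses C-silylation.

Step 7
Reactants: 9 5-hydroxy-6,7-dimethoxy-2-[(E)-2-nitroethenyl]-4H-chromen-4-one; 12 (1Z,3Z)-1,4-dimethoxy-1,3-bis[(trimethylsilyl)oxy]buta-1,3-diene
Product: 16 5,3',5'-trihydroxy-6,7,2'-trimethoxyflavone [2-(3,5-dihydroxy-2-methoxyphenyl)-5-hydroxy-6,7-dimethoxy-4H-chromen-4-one], via silyl ether 13 (not isolated), via cycloadduct 14 (not isolated), via nitro dione 15 (not isolated)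
Conditions: BSA (N,O-bis(trimethylsilyl)acetamide, 1.2 equiv), toluene–THF, 60 °C; then 12 (2.5 equiv), 0 → 50 °C, Ar; then 1 M HCl, THF, 0 °C → rt; then DBU (3 equiv), dry THF, 0 °C → rt; pH 7 phosphate buffer
Reagents that add atoms: none
Why: BSA first converts the chelated 5-OH into silyl ether 13 so that the phenol cannot protonate the ketene silyl acetal. The electron-rich diene 12, whose nucleophilic terminus is the methoxy-bearing C4, then adds to the nitroalkene carbon β to the nitro group (the carbon on C2), forming C1'–C2', and the ketene acetal carbon bonds to the nitro-bearing carbon, forming C5'–C6'; ring B is thus closed in a [4+2] mode, either concerted and asynchronous or by Michael addition and six-membered collapse of the nitronate carbon onto the oxygen-stabilised allyl cation. The closest known reaction type is the Diels–Alder reaction of 1-alkoxy-1,3-bis(silyloxy)dienes and 1-methoxy-3-silyloxydienes with nitroalkenes used as alkyne equivalents, followed by loss of nitrous acid to give phenols. The regioselectivity needed is secured by the nitro group, a far stronger acceptor than the vinylogous ester of ring C, which alone would polarise the alkene the other way. Aqueous acid then hydrolyses the mixed silyl methyl ketal at C5' (with loss of methanol), the silyl enol ether at C3' and the aryl silyl ether to give nitro dione 15; doing this before base is added prevents the nitronate from expelling a ketal oxygen. DBU removes the C1' hydrogen, which is vinylogously acidified by the C4 carbonyl, and nitrite leaves from C6' in preference to methoxide from C2' because it is by far the better leaving group; enolisation gives the arene with OMe at C2' and OH at C3' and C5'. The four stereocentres of 14 form without control and need none, since all are destroyed. Nitrite is washed out at pH 7 so that the electron-rich ring B is not nitrosated.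

## Compound list

1 | 3,4,5-trimethoxyphenol | COc1cc(O)cc(OC)c1OC | starting material
2 | 1-(6-hydroxy-2,3,4-trimethoxyphenyl)ethan-1-one | CC(=O)c1c(O)cc(OC)c(OC)c1OC | intermediate
3 | methyl 2,2-dimethoxyacetate | COC(OC)C(=O)OC | starting material
4 | 1-(6-hydroxy-2,3,4-trimethoxyphenyl)-4,4-dimethoxybutane-1,3-dione (keto form shown) | COC(OC)C(=O)CC(=O)c1c(O)cc(OC)c(OC)c1OC | intermediate
5 | 2-(dimethoxymethyl)-5,6,7-trimethoxy-4H-chromen-4-one | COC(OC)c1cc(=O)c2c(OC)c(OC)c(OC)cc2o1 | intermediate
6 | 2-[chloro(methoxy)methyl]-5-[(dichloroboranyl)oxy]-6,7-dimethoxy-4H-chromen-4-one (racemic, boron chelated by the C4 carbonyl) | COC(Cl)c1cc(=O)c2c(OB(Cl)Cl)c(OC)c(OC)cc2o1 | intermediate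
7 | 5-hydroxy-6,7-dimethoxy-4-oxo-4H-chromene-2-carbaldehyde | COc1cc2oc(C=O)cc(=O)c2c(O)c1OC | intermediate
8 | nitromethane | C[N+](=O)[O-] | starting material
9 | 5-hydroxy-6,7-dimethoxy-2-[(E)-2-nitroethenyl]-4H-chromen-4-one | COc1cc2oc(/C=C/[N+](=O)[O-])cc(=O)c2c(O)c1OC | intermediate
10 | methyl 4-methoxy-3-oxobutanoate | COCC(=O)CC(=O)OC | starting material
11 | methyl (2Z)-4-methoxy-3-[(trimethylsilyl)oxy]but-2-enoate | COC/C(O[Si](C)(C)C)=C/C(=O)OC | intermediate
12 | (1Z,3Z)-1,4-dimethoxy-1,3-bis[(trimethylsilyl)oxy]buta-1,3-diene | CO/C=C(O[Si](C)(C)C)/C=C(/OC)O[Si](C)(C)C | intermediate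
13 | 6,7-dimethoxy-2-[(E)-2-nitroethenyl]-5-[(trimethylsilyl)oxy]-4H-chromen-4-one | COc1cc2oc(/C=C/[N+](=O)[O-])cc(=O)c2c(O[Si](C)(C)C)c1OC | intermediate
14 | 2-{2,5-dimethoxy-6-nitro-3,5-bis[(trimethylsilyl)oxy]cyclohex-3-en-1-yl}-6,7-dimethoxy-5-[(trimethylsilyl)oxy]-4H-chromen-4-one (mixture of diastereomers) | COC1C(c2cc(=O)c3c(O[Si](C)(C)C)c(OC)c(OC)cc3o2)C([N+](=O)[O-])C(OC)(O[Si](C)(C)C)C=C1O[Si](C)(C)C | intermediate
15 | 5-(5-hydroxy-6,7-dimethoxy-4-oxo-4H-chromen-2-yl)-4-methoxy-6-nitrocyclohexane-1,3-dione (mixture of diastereomers and enol forms) | COC1C(c2cc(=O)c3c(O)c(OC)c(OC)cc3o2)C([N+](=O)[O-])C(=O)CC1=O | intermediate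
16 | 5,3',5'-trihydroxy-6,7,2'-trimethoxyflavone [2-(3,5-dihydroxy-2-methoxyphenyl)-5-hydroxy-6,7-dimethoxy-4H-chromen-4-one] | COc1cc2oc(-c3cc(O)cc(O)c3OC)cc(=O)c2c(O)c1OC | target

## Step count and least certain steps

Total: 7 steps. Longest linear sequence: 5 steps (steps 1, 2, 3, 4 and 7); the branch to 12 has 2 steps (5 and 6) before it joins in step 7.

Step 7 (key step). Several processes may divert it:
- conjugate addition of the diene without ring closure;
- reaction of the nitroalkene as a heterodiene at the C3–C4 enol ether of 12, giving a cyclic nitronate instead of the carbocycle;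
- desilylation of 12 by adventitious protons;
- nucleophilic ring cleavage of the α-nitro ketone during the base stage;
- nitrosation of ring B if nitrite is still present on acidification.

The pairing is untested and both partners are highly polarised, so a stepwise path with competing closures is plausible. The fallback leaves the cycloaddition for an annulation of known type; it sets out from 7 and comes back at 16.
- Wittig olefination of 7 with Ph3P=CHC(O)CH3 (toluene, 60 °C) should give 5-hydroxy-6,7-dimethoxy-2-[(1E)-3-oxobut-1-en-1-yl]-4H-chromen-4-one F1.
- Michael addition of dimethyl 2-methoxypropanedioate (the reagent A10 of alternative 3; NaOMe, MeOH, 0 °C → reflux) to the enone carbon next to ring C, followed by Claisen closure, should give methyl 6-(5-hydroxy-6,7-dimethoxy-4-oxo-4H-chromen-2-yl)-1-methoxy-2,4-dioxocyclohexane-1-carboxylate F2.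
- Hot aqueous HCl in AcOH should hydrolyse and decarboxylate it to 5-(5-hydroxy-6,7-dimethoxy-4-oxo-4H-chromen-2-yl)-4-methoxycyclohexane-1,3-dione F3.
- Dehydrogenation over Pd/C in refluxing mesitylene should aromatise F3 to 16.

Step 3. Over-demethylation at C6 is the main danger, because the acetal consumes BCl3 and an excess is needed; decomposition of the electrophilic chloro ether or incomplete unmasking of the acetal next to the electron-poor pyrone may also occur. The fallback separates the two tasks; it sets out from 2 and comes back at 7.
- Claisen condensation of 2 with ethyl acetate (NaH, THF, reflux) and closure in HCl/MeOH should give 5,6,7-trimethoxy-2-methyl-4H-chromen-4-one F4.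
- BCl3 (1.2 equiv, CH2Cl2, −78 → 0 °C) then has only the peri ether to cleave and should give 5-hydroxy-6,7-dimethoxy-2-methyl-4H-chromen-4-one F5.
- Riley oxidation of the activated 2-methyl group (SeO2, 1,4-dioxane, reflux) should give 7.

Step 4. Oligomerisation of the highly electrophilic product, a second addition of nitromethane, or attack of ammonia on C2 of the pyrone may occur under prolonged heating. The fallback replaces the one-flask condensation by a discrete addition–elimination sequence; it sets out from 7 and comes back at 9.
- Nitroaldol addition of 8 to 7 at 0 °C with catalytic iPr2NEt in THF should give 5-hydroxy-2-(1-hydroxy-2-nitroethyl)-6,7-dimethoxy-4H-chromen-4-one F6 (racemic), which is isolated.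
- Mesylation of the secondary alcohol (MsCl, Et3N, CH2Cl2, −20 °C), toward which the chelated 5-OH is far less reactive, gives 1-(5-hydroxy-6,7-dimethoxy-4-oxo-4H-chromen-2-yl)-2-nitroethyl methanesulfonate F7.
- F7 loses methanesulfonic acid in the same flask to give 9.

Step 2. Incomplete intermolecular acylation of the hindered, electron-rich dianion, or loss of the acetal during ring closure, may lower the throughput. The fallback makes the acylation intramolecular; it sets out from 2 and comes back at 5.
- Saponification of 3 (LiOH, THF–H2O) gives 2,2-dimethoxyacetic acid F8.
- Esterification of the phenol of 2 (EDC·HCl, DMAP, CH2Cl2) gives 2-acetyl-3,4,5-trimethoxyphenyl 2,2-dimethoxyacetate F9.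
- KOtBu in THF then effects the Baker–Venkataraman acyl shift to 4, which is closed in HCl/MeOH to 5.

## Further compounds

F1 | step 7 | 5-hydroxy-6,7-dimethoxy-2-[(1E)-3-oxobut-1-en-1-yl]-4H-chromen-4-one | CC(=O)/C=C/c1cc(=O)c2c(O)c(OC)c(OC)cc2o1
F2 | step 7 | methyl 6-(5-hydroxy-6,7-dimethoxy-4-oxo-4H-chromen-2-yl)-1-methoxy-2,4-dioxocyclohexane-1-carboxylate (mixture of diastereomers) | COC(=O)C1(OC)C(=O)CC(=O)CC1c1cc(=O)c2c(O)c(OC)c(OC)cc2o1
F3 | step 7 | 5-(5-hydroxy-6,7-dimethoxy-4-oxo-4H-chromen-2-yl)-4-methoxycyclohexane-1,3-dione (mixture of diastereomers) | COC1C(=O)CC(=O)CC1c1cc(=O)c2c(O)c(OC)c(OC)cc2o1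
F4 | step 3 | 5,6,7-trimethoxy-2-methyl-4H-chromen-4-one | Cc1cc(=O)c2c(OC)c(OC)c(OC)cc2o1
F5 | step 3 | 5-hydroxy-6,7-dimethoxy-2-methyl-4H-chromen-4-one | Cc1cc(=O)c2c(O)c(OC)c(OC)cc2o1
F6 | step 4 | 5-hydroxy-2-(1-hydroxy-2-nitroethyl)-6,7-dimethoxy-4H-chromen-4-one (racemic) | COc1cc2oc(C(O)C[N+](=O)[O-])cc(=O)c2c(O)c1OC
F7 | step 4 | 1-(5-hydroxy-6,7-dimethoxy-4-oxo-4H-chromen-2-yl)-2-nitroethyl methanesulfonate (racemic) | COc1cc2oc(C(OS(C)(=O)=O)C[N+](=O)[O-])cc(=O)c2c(O)c1OC
F8 | step 2 | 2,2-dimethoxyacetic acid | COC(OC)C(=O)O
F9 | step 2 | 2-acetyl-3,4,5-trimethoxyphenyl 2,2-dimethoxyacetate | COC(OC)C(=O)Oc1cc(OC)c(OC)c(OC)c1C(C)=O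
A1 | alternative 1 | (Z)-2-(benzyloxy)-N-hydroxy-4,5,6-trimethoxybenzene-1-carboximidoyl chloride | COc1cc(OCc2ccccc2)c(/C(Cl)=N/O)c(OC)c1OC
A2 | alternative 1 | 2-(benzyloxy)-4,5,6-trimethoxybenzonitrile oxide | COc1cc(OCc2ccccc2)c(C#[N+][O-])c(OC)c1OC
A3 | alternative 1 | 1,5-bis(benzyloxy)-3-ethynyl-2-methoxybenzene | C#Cc1cc(OCc2ccccc2)cc(OCc2ccccc2)c1OC
A4 | alternative 1 | 3-[2-(benzyloxy)-4,5,6-trimethoxyphenyl]-5-[3,5-bis(benzyloxy)-2-methoxyphenyl]isoxazole | COc1cc(OCc2ccccc2)c(-c2cc(-c3cc(OCc4ccccc4)cc(OCc4ccccc4)c3OC)on2)c(OC)c1OC
A5 | alternative 2 | 3,4,5-trimethoxy-2-(trimethylsilyl)phenyl trifluoromethanesulfonate | COc1cc(OS(=O)(=O)C(F)(F)F)c([Si](C)(C)C)c(OC)c1OC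
A6 | alternative 2 | 3,4,5-trimethoxybenzyne (1,2-didehydro-3,4,5-trimethoxybenzene) | COC1=C(OC)C(OC)=CC#C1
A7 | alternative 2 | 3-[3,5-bis(benzyloxy)-2-methoxyphenyl]prop-2-ynoic acid | COc1c(OCc2ccccc2)cc(OCc2ccccc2)cc1C#CC(=O)O
A8 | alternative 2 | 3',5'-bis(benzyloxy)-5,6,7,2'-tetramethoxyflavone | COc1cc2oc(-c3cc(OCc4ccccc4)cc(OCc4ccccc4)c3OC)cc(=O)c2c(OC)c1OC
A9 | alternative 3 | 5-hydroxy-6,7-dimethoxy-2-[(1E)-3-oxobut-1-en-1-yl]-4H-chromen-4-one | CC(=O)/C=C/c1cc(=O)c2c(O)c(OC)c(OC)cc2o1
A10 | alternative 3 | dimethyl 2-methoxypropanedioate | COC(C(=O)OC)C(=O)OC
A11 | alternative 3 | methyl 6-(5-hydroxy-6,7-dimethoxy-4-oxo-4H-chromen-2-yl)-1-methoxy-2,4-dioxocyclohexane-1-carboxylate (mixture of diastereomers) | COC(=O)C1(OC)C(=O)CC(=O)CC1c1cc(=O)c2c(O)c(OC)c(OC)cc2o1
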